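## Retrosynthetic overview

1. Kazinol H is disconnected to its isomer, the (2S)-flavan bis-ether (ring A: 7-O-prenyl; ring B: 4'-O-1,1-dimethylpropargyl, free 5'-OH, 2'-prenyl). One heating should turn the propargyl ether into the 2,2-dimethylpyran ring (bonds C3'–CH and O4'–CMe2) and the prenyl ether into the C6 1,1-dimethylallyl group with free 7-OH.
2. Enabling feature: both C5 units sit on ring carbons ortho to a phenol oxygen. C3' lies beside O4' on ring B (the other ortho carbon, C5', is blocked by OH), and C6 lies beside O7 on ring A (para to O1). Each unit can therefore be passed from oxygen to carbon by a [3,3] shift, without protecting groups.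
3. The bis-ether comes from an (R)-1,3-diarylpropan-1-ol (Mitsunobu closure of O1–C2 with inversion), this from the dihydrochalcone (CBS reduction), this from the chalcone (1,4-reduction), and this from a ring B acetophenone plus a ring A salicylaldehyde (Claisen–Schmidt).
4. The ring B acetophenone comes from 1-(2-bromo-4,5-dimethoxyphenyl)ethanone (demethylation, Stille prenylation, O-propargylation of the OH para to the acetyl group). The ring A aldehyde comes from 2,4-dihydroxybenzaldehyde (4-O-prenylation).
5. Ring order: benzene rings A and B are bought; the chroman pyran ring (ring C) is closed in step 8; the dimethylpyran ring of the chromene is closed last, in step 9.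

Key step: step 9

Remark: 1-(2-bromo-4,5-dimethoxyphenyl)ethan-1-one, 2,4-dihydroxybenzaldehyde, tributyl(3-methylbut-2-en-1-yl)stannane, 3-chloro-3-methylbut-1-yne and 1-bromo-3-methylbut-2-ene are taken as catalogue compounds; flavan numbering (O1, C2–C4, C4a, C5–C8, C8a; ring B C1'–C6') is used throughout.

## Route

Step 1
Reactants: 1 1-(2-bromo-4,5-dimethoxyphenyl)ethan-1-one
Product: 2 1-(2-bromo-4,5-dihydroxyphenyl)ethan-1-one
Conditions: BBr3 (3 equiv), CH2Cl2, −78 °C to rt; then MeOH/H2O
Reagents that add atoms: none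
Why: Lewis acid cleavage of aryl methyl ethers with BBr3 should free both phenols, while the aryl bromide and the aryl ketone are inert.

Step 2
Reactants: 2 1-(2-bromo-4,5-dihydroxyphenyl)ethan-1-one
Product: 3 1-[4,5-dihydroxy-2-(3-methylbut-2-en-1-yl)phenyl]ethan-1-one
Conditions: tributyl(3-methylbut-2-en-1-yl)stannane (1.3 equiv), Pd(PPh3)4 (5 mol %), DMF, 90 °C, argon
Reagents that add atoms: tributyl(3-methylbut-2-en-1-yl)stannane, CCCC[Sn](CCCC)(CCCC)CC=C(C)C
Why: Stille coupling of the ortho-acetyl aryl bromide, in which reductive elimination at the unsubstituted terminus of the allyl palladium intermediate should give the linear prenyl arene and the neutral, base-free medium should tolerate the free catechol.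

Step 3
Reactants: 3 1-[4,5-dihydroxy-2-(3-methylbut-2-en-1-yl)phenyl]ethan-1-one
Product: 4 1-[5-hydroxy-4-(2-methylbut-3-yn-2-yloxy)-2-(3-methylbut-2-en-1-yl)phenyl]ethan-1-one
Conditions: 3-chloro-3-methylbut-1-yne (1.2 equiv), DBU (1.1 equiv), CuCl2·2H2O (1 mol %), MeCN, 0 °C, argon
Reagents that add atoms: 3-chloro-3-methylbut-1-yne, CC(C)(Cl)C#C
Why: Copper-catalysed propargylic O-alkylation with one equivalent of base, in which only the 4-OH (acidified by the para acetyl group) should be deprotonated and etherified, leaving the 5-OH free.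

Step 4
Reactants: 5 2,4-dihydroxybenzaldehyde
Product: 6 2-hydroxy-4-[(3-methylbut-2-en-1-yl)oxy]benzaldehyde
Conditions: 1-bromo-3-methylbut-2-ene (1.05 equiv), K2CO3 (1.1 equiv), acetone, rt to 40 °C
Reagents that add atoms: 1-bromo-3-methylbut-2-ene, CC(C)=CCBr
Why: Williamson etherification should occur at the 4-OH only, because the 2-OH is held in a hydrogen bond to the aldehyde and is much less nucleophilic.

Step 5
Reactants: 4 1-[5-hydroxy-4-(2-methylbut-3-yn-2-yloxy)-2-(3-methylbut-2-en-1-yl)phenyl]ethan-1-one; 6 2-hydroxy-4-[(3-methylbut-2-en-1-yl)oxy]benzaldehyde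
Product: 7 (E)-3-{2-hydroxy-4-[(3-methylbut-2-en-1-yl)oxy]phenyl}-1-[5-hydroxy-4-(2-methylbut-3-yn-2-yloxy)-2-(3-methylbut-2-en-1-yl)phenyl]prop-2-en-1-one
Conditions: KOH (50% aq., 10 equiv), EtOH, rt, argon; work-up at pH 6
Reagents that add atoms: none
Why: Claisen–Schmidt (crossed aldol) condensation of the methyl ketone enolate with the non-enolisable aldehyde should give the E-enone after loss of water, with both ethers and both phenols stable to aqueous KOH at room temperature.

Step 6
Reactants: 7 (E)-3-{2-hydroxy-4-[(3-methylbut-2-en-1-yl)oxy]phenyl}-1-[5-hydroxy-4-(2-methylbut-3-yn-2-yloxy)-2-(3-methylbut-2-en-1-yl)phenyl]prop-2-en-1-one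
Product: 8 3-{2-hydroxy-4-[(3-methylbut-2-en-1-yl)oxy]phenyl}-1-[5-hydroxy-4-(2-methylbut-3-yn-2-yloxy)-2-(3-methylbut-2-en-1-yl)phenyl]propan-1-one
Conditions: Na2S2O4 (5 equiv), NaHCO3 (10 equiv), dioxane/H2O 1:1, 80 °C, argon
Reagents that add atoms: none
Why: Dithionite conjugate reduction should saturate only the enone C=C and leave the isolated alkenes, the terminal alkyne and the ketone untouched.

Step 7
Reactants: 8 3-{2-hydroxy-4-[(3-methylbut-2-en-1-yl)oxy]phenyl}-1-[5-hydroxy-4-(2-methylbut-3-yn-2-yloxy)-2-(3-methylbut-2-en-1-yl)phenyl]propan-1-one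
Product: 9 (1R)-3-{2-hydroxy-4-[(3-methylbut-2-en-1-yl)oxy]phenyl}-1-[5-hydroxy-4-(2-methylbut-3-yn-2-yloxy)-2-(3-methylbut-2-en-1-yl)phenyl]propan-1-ol
Conditions: (S)-2-methyl-CBS-oxazaborolidine (20 mol %), catecholborane (4 equiv), toluene, −78 to −40 °C; then MeOH, pH 7 buffer
Reagents that add atoms: none
Why: Corey–Bakshi–Shibata reduction, in which the (S)-oxazaborolidine binds the ketone with the aryl group as the large substituent and should deliver hydride to give the (R)-carbinol; catecholborane at low temperature does not hydroborate the alkenes or the alkyne, and the excess covers the two phenols.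

Step 8
Reactants: 9 (1R)-3-{2-hydroxy-4-[(3-methylbut-2-en-1-yl)oxy]phenyl}-1-[5-hydroxy-4-(2-methylbut-3-yn-2-yloxy)-2-(3-methylbut-2-en-1-yl)phenyl]propan-1-ol
Product: 10 5-{(2S)-7-[(3-methylbut-2-en-1-yl)oxy]chroman-2-yl}-2-(2-methylbut-3-yn-2-yloxy)-4-(3-methylbut-2-en-1-yl)phenol
Conditions: PPh3 (1.5 equiv), DIAD (1.5 equiv), THF (0.02 M), 0 °C to rt
Reagents that add atoms: none
Why: Intramolecular Mitsunobu etherification, in which the ring A phenol displaces the oxyphosphonium group in a 6-exo-tet SN2 closure with inversion, so the (R)-carbinol should give the (2S)-chroman.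

Step 9
Reactants: 10 5-{(2S)-7-[(3-methylbut-2-en-1-yl)oxy]chroman-2-yl}-2-(2-methylbut-3-yn-2-yloxy)-4-(3-methylbut-2-en-1-yl)phenol
Product: 13 kazinol H, via ring B o-quinone methide 11 (not isolated), via chromene prenyl ether 12 (not isolated)
Conditions: N,N-diethylaniline (degassed, 0.02 M), argon, 140 °C, 3 h, then 195 °C, 2 h
Reagents that add atoms: none
Why: At 140 °C the aryl 1,1-dimethylpropargyl ether of ring B undergoes a propargyl Claisen ([3,3]) shift to C3', the only hydrogen-bearing carbon ortho to O4' (C5' carries OH), which makes the C3'–CH bond as an allene; enolisation and a [1,5]-hydrogen shift give o-quinone methide 11, and its thermal oxa-6π electrocyclisation (disrotatory, six-membered ring) makes the O4'–CMe2 bond and closes the pyran ring to chromene 12. At 195 °C the aryl prenyl ether of ring A then undergoes the aromatic Claisen rearrangement through a chair [3,3] transition state with allyl inversion, so that the CMe2 terminus bonds to C6, and tautomerisation of the dienone frees the 7-OH to give 13. The closest known reaction types are the thermal conversion of aryl 1,1-dimethylpropargyl ethers into 2,2-dimethyl-2H-chromenes and the ortho-Claisen rearrangement of aryl prenyl ethers into o-(1,1-dimethylallyl)phenols. No new stereocentre is formed, and C2 takes no part, so the (2S) configuration from step 8 is kept. The selectivity needed is C6 over C8 on ring A: C6 is para to the ring oxygen O1 and flanked only by C5–H, whereas C8 is squeezed between O1 and O7, so the electronic bias of a meta alkoxy group and the bulk of the tertiary terminus both point to C6. The basic aprotic solvent and the short second stage are chosen to hold back acid-catalysed cyclisation and the abnormal Claisen isomerisation of the newly formed phenol.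

## Compound list

1 | 1-(2-bromo-4,5-dimethoxyphenyl)ethan-1-one | CC(=O)c1cc(OC)c(OC)cc1Br | starting material
2 | 1-(2-bromo-4,5-dihydroxyphenyl)ethan-1-one | CC(=O)c1cc(O)c(O)cc1Br | intermediate
3 | 1-[4,5-dihydroxy-2-(3-methylbut-2-en-1-yl)phenyl]ethan-1-one | CC(=O)c1cc(O)c(O)cc1CC=C(C)C | intermediate
4 | 1-[5-hydroxy-4-(2-methylbut-3-yn-2-yloxy)-2-(3-methylbut-2-en-1-yl)phenyl]ethan-1-one | CC(=O)c1cc(O)c(OC(C)(C)C#C)cc1CC=C(C)C | intermediate
5 | 2,4-dihydroxybenzaldehyde | O=Cc1ccc(O)cc1O | starting material
6 | 2-hydroxy-4-[(3-methylbut-2-en-1-yl)oxy]benzaldehyde | O=Cc1ccc(OCC=C(C)C)cc1O | intermediate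
7 | (E)-3-{2-hydroxy-4-[(3-methylbut-2-en-1-yl)oxy]phenyl}-1-[5-hydroxy-4-(2-methylbut-3-yn-2-yloxy)-2-(3-methylbut-2-en-1-yl)phenyl]prop-2-en-1-one | O=C(/C=C/c1ccc(OCC=C(C)C)cc1O)c1cc(O)c(OC(C)(C)C#C)cc1CC=C(C)C | intermediate
8 | 3-{2-hydroxy-4-[(3-methylbut-2-en-1-yl)oxy]phenyl}-1-[5-hydroxy-4-(2-methylbut-3-yn-2-yloxy)-2-(3-methylbut-2-en-1-yl)phenyl]propan-1-one | O=C(CCc1ccc(OCC=C(C)C)cc1O)c1cc(O)c(OC(C)(C)C#C)cc1CC=C(C)C | intermediate
9 | (1R)-3-{2-hydroxy-4-[(3-methylbut-2-en-1-yl)oxy]phenyl}-1-[5-hydroxy-4-(2-methylbut-3-yn-2-yloxy)-2-(3-methylbut-2-en-1-yl)phenyl]propan-1-ol | O[C@H](CCc1ccc(OCC=C(C)C)cc1O)c1cc(O)c(OC(C)(C)C#C)cc1CC=C(C)C | intermediate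
10 | 5-{(2S)-7-[(3-methylbut-2-en-1-yl)oxy]chroman-2-yl}-2-(2-methylbut-3-yn-2-yloxy)-4-(3-methylbut-2-en-1-yl)phenol | CC(C)=CCOc1ccc2c(c1)O[C@H](c1cc(O)c(OC(C)(C)C#C)cc1CC=C(C)C)CC2 | intermediate
11 | ring B o-quinone methide: 2-hydroxy-4-{(2S)-7-[(3-methylbut-2-en-1-yl)oxy]chroman-2-yl}-5-(3-methylbut-2-en-1-yl)-6-(3-methylbut-2-en-1-ylidene)cyclohexa-2,4-dien-1-one | CC(C)=CCOc1ccc2c(c1)O[C@H](C1=C(CC=C(C)C)C(=CC=C(C)C)C(=O)C(O)=C1)CC2 | intermediate (not isolated)
12 | chromene prenyl ether: 2,2-dimethyl-5-(3-methylbut-2-en-1-yl)-6-{(2S)-7-[(3-methylbut-2-en-1-yl)oxy]chroman-2-yl}-2H-chromen-8-ol | CC(C)=CCOc1ccc2c(c1)O[C@H](c1cc(O)c3c(c1CC=C(C)C)C=CC(C)(C)O3)CC2 | intermediate (not isolated)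
13 | kazinol H: 6-[(2S)-7-hydroxy-6-(2-methylbut-3-en-2-yl)chroman-2-yl]-2,2-dimethyl-5-(3-methylbut-2-en-1-yl)-2H-chromen-8-ol | C=CC(C)(C)c1cc2c(cc1O)O[C@H](c1cc(O)c3c(c1CC=C(C)C)C=CC(C)(C)O3)CC2 | target

## Step count and risks

Total step count: 9. Longest linear sequence: 8 steps (steps 1, 2, 3, 5, 6, 7, 8 and 9).

Steps most likely to fail:

1. Step 9. The ring A shift may go in part to C8, and the freed o-(1,1-dimethylallyl)phenol may react further at the temperature of the second stage (abnormal Claisen isomerisation, loss of the C5 unit). The fallback separates the two rearrangements and traps the phenol as it forms. It sets out from 10, which is heated only to 140 °C in xylene so that the chromene prenyl ether 12 can be isolated. Compound 12 is then rearranged at 190 °C in N,N-diethylaniline containing acetic anhydride (sealed tube), so that the 5'-OH is acetylated first and the 7-OH is captured on formation, which should give kazinol H diacetate F1. A C8 isomer, if formed, would be removed at this less polar stage. Methanolysis (K2CO3, MeOH, rt) comes back to the route at 13.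

2. Step 2. The free catechol may slow oxidative addition into the electron-rich ring, bind the catalyst or degrade oxidatively. The fallback is a protecting-group detour that sets out from 2. Silylation (TBSCl, imidazole, DMF) should give 1-[2-bromo-4,5-bis(tert-butyldimethylsilyloxy)phenyl]ethan-1-one F2. The same Stille coupling should then give 1-[4,5-bis(tert-butyldimethylsilyloxy)-2-(3-methylbut-2-en-1-yl)phenyl]ethan-1-one F3. Desilylation (TBAF, AcOH, THF, 0 °C) comes back to the route at 3.

3. Step 6. Reduction of the electron-rich phenolic enone by dithionite may be incomplete, or sulfinate adducts and ketone reduction may compete. The fallback sets out from 7 and replaces steps 6 and 7 by one tandem asymmetric transfer hydrogenation (RuCl[(R,R)-TsDPEN](p-cymene), HCO2H/Et3N 5:2, 40 °C). This should reduce first the conjugated C=C and then the ketone to the (R)-carbinol, a known behaviour of 2-hydroxychalcones; the unconjugated tertiary propargylic alkyne is expected to be spared. It comes back to the route at 9 and makes no new compound (F0).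

Further compounds
F1 | step 9 | kazinol H diacetate: 6-[(2S)-7-acetoxy-6-(2-methylbut-3-en-2-yl)chroman-2-yl]-2,2-dimethyl-5-(3-methylbut-2-en-1-yl)-2H-chromen-8-yl acetate | C=CC(C)(C)c1cc2c(cc1OC(C)=O)O[C@H](c1cc(OC(C)=O)c3c(c1CC=C(C)C)C=CC(C)(C)O3)CC2
F2 | step 2 | 1-[2-bromo-4,5-bis(tert-butyldimethylsilyloxy)phenyl]ethan-1-one | CC(=O)c1cc(O[Si](C)(C)C(C)(C)C)c(O[Si](C)(C)C(C)(C)C)cc1Br
F3 | step 2 | 1-[4,5-bis(tert-butyldimethylsilyloxy)-2-(3-methylbut-2-en-1-yl)phenyl]ethan-1-one | CC(=O)c1cc(O[Si](C)(C)C(C)(C)C)c(O[Si](C)(C)C(C)(C)C)cc1CC=C(C)C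
F0 | step 6 | none | none
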